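**Retrosynthetic overview**
- Quinone 13 comes from the phenol 12 by para-oxidation; 12 comes from the cyclohexenol 10 by dehydrogenative aromatisation. The molecule has one ring and it is formed once.
- Ring (key step): C1–C6 closure of an acyclic, fully functionalised 2-methoxy-8-angeloyloxy-farnesal 9 by intramolecular carbonyl-ene (Prins-type) reaction. This is the aldehyde counterpart of the farnesyl → bisabolyl cyclisation and ends, like β-bisabolene formation, with loss of a C14 hydrogen to give the exocyclic methylene.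
- Aldehyde 9 comes from the C13 methyl ketone 4 by a two-carbon homologation with lithiated 1,2-dimethoxyethene, then angeloylation.
- The C8 stereocentre comes from Brown allylation of keto-enal 2 (SeO2 oxidation of sulcatone); the prenyl end is made by cross-metathesis.

Assumption: the target is read as a bisabolane quinone and positions are numbered as in farnesane: ring C1–C6 (C1 and C4 carbonyls, OMe on C2, C15 methyl on C3, side chain on C6), exocyclic C7=C14, stereocentre C8 (S).

Step 1
Reactants: 1 6-methylhept-5-en-2-one (sulcatone)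
Product: 2 (2E)-2-methyl-6-oxohept-2-enal
Conditions: SeO2 (1.1 equiv), 95% EtOH, reflux
Reagents that add atoms: selenium dioxide, O=[Se]=O
Why: SeO2 allylic oxidation (ene reaction then [2,3]-sigmatropic shift) attacks the methyl group trans to the chain of the trisubstituted alkene and so gives the (E)-enal, while the ketone is left alone at ethanol reflux.

Step 2
Reactants: 2 (2E)-2-methyl-6-oxohept-2-enal
Product: 3 (5E,7S)-7-hydroxy-6-methyldeca-5,9-dien-2-one
Conditions: (−)-Ipc2B(allyl) (1.05 equiv), Et2O, −100 to −78 °C; then NaOH, H2O2, 0 °C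
Reagents that add atoms: (−)-B-allyldiisopinocampheylborane, C=CCB([C@@H]1C[C@@H]2C[C@H]([C@H]1C)C2(C)C)[C@@H]1C[C@@H]2C[C@H]([C@H]1C)C2(C)C
Why: Brown asymmetric allylboration through a chair six-membered transition state, in which the reagent derived from (+)-α-pinene adds allyl to the Si face of the aldehyde (the sense that turns benzaldehyde into (S)-1-phenylbut-3-en-1-ol) and so sets C8 as (S), the enal reacting far faster than the methyl ketone at −100 °C.

Step 3
Reactants: 3 (5E,7S)-7-hydroxy-6-methyldeca-5,9-dien-2-one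
Product: 4 (5E,7S)-7-hydroxy-6,10-dimethylundeca-5,9-dien-2-one
Conditions: 2-methyl-2-butene (neat, excess), second-generation Grubbs catalyst RuCl2(=CHPh)(PCy3)(H2IMes) (3 mol %), 40 °C
Reagents that add atoms: 2-methyl-2-butene, CC=C(C)C
Why: Olefin cross-metathesis of the terminal alkene with 2-methyl-2-butene installs the prenyl end and releases propene, the trisubstituted alkene and the free alcohol being inert and C8 untouched.

Step 4
Reactants: 4 (5E,7S)-7-hydroxy-6,10-dimethylundeca-5,9-dien-2-one; 5 1,2-dimethoxyethene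
Product: 7 (6E,8S)-8-hydroxy-2-methoxy-3,7,11-trimethyldodeca-2,6,10-trienal (2E/2Z mixture), via carbinol adduct 6 (not isolated)
Conditions: 5 (2.6 equiv), t-BuLi (2.5 equiv), THF, −78 to −20 °C; 4, −78 °C; then 1 M HCl, THF, 0 °C
Reagents that add atoms: water, O
Why: An α-lithiated enol ether (the open-chain counterpart of 2-lithio-5,6-dihydro-1,4-dioxine) adds 1,2 to the ketone, and acid then ionises the tertiary allylic alcohol to a dialkoxy-stabilised allyl cation that takes up water at C1 and loses methanol, an allylic transposition that amounts to a two-carbon homologation to the α-methoxy enal.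

Step 5
Reactants: 7 (6E,8S)-8-hydroxy-2-methoxy-3,7,11-trimethyldodeca-2,6,10-trienal; 8 angelic acid
Product: 9 (6E,8S)-2-methoxy-3,7,11-trimethyl-1-oxododeca-2,6,10-trien-8-yl (2Z)-2-methylbut-2-enoate (2E/2Z mixture)
Conditions: 8 (1.5 equiv), 2,4,6-Cl3C6H2COCl (1.5 equiv), Et3N (3 equiv), toluene, rt; then 7, 80 °C, no DMAP
Reagents that add atoms: none
Why: Yamaguchi esterification through the pre-formed mixed anhydride, run without DMAP so that the (Z)-angelate is not isomerised to the tiglate, and with retention at C8 because the C8–O bond is not broken.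

Step 6 (key step)
Reactants: 9 (6E,8S)-2-methoxy-3,7,11-trimethyl-1-oxododeca-2,6,10-trien-8-yl (2Z)-2-methylbut-2-enoate
Product: 10 (3S)-2-(2-hydroxy-3-methoxy-4-methylcyclohex-3-en-1-yl)-6-methylhepta-1,5-dien-3-yl (2Z)-2-methylbut-2-enoate (ring diastereomers)
Conditions: Me2AlCl (1.5 equiv), CH2Cl2, −78 to 0 °C; aq. KNaC4H4O6 work-up
Reagents that add atoms: none
Why: Lewis-acid-promoted intramolecular carbonyl-ene (Prins-type) cyclisation in which C1 bonds to C6 through a six-membered transition state and a C14 hydrogen passes to oxygen to leave the exocyclic methylene; the C8 hydrogen is expected to be spared because it sits on the ester-bearing carbon, the 2Z isomer (formyl trans to C4) is expected to equilibrate in the aluminium complex, the new C1 and C6 centres form as a mixture that aromatisation erases, and C8 is untouched.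

Step 7
Reactants: 10 (3S)-2-(2-hydroxy-3-methoxy-4-methylcyclohex-3-en-1-yl)-6-methylhepta-1,5-dien-3-yl (2Z)-2-methylbut-2-enoate
Product: 12 (3S)-2-(2-hydroxy-3-methoxy-4-methylphenyl)-6-methylhepta-1,5-dien-3-yl (2Z)-2-methylbut-2-enoate, via methoxy enone 11 (not isolated)
Conditions: DDQ (2.2 equiv), dry 1,4-dioxane, rt to 50 °C
Reagents that add atoms: none
Why: DDQ dehydrogenation in two hydride abstractions, first oxidation of the enol-ether-activated allylic alcohol to the enone and then aromatisation of the cyclohexenone through its dienol (enolised toward the doubly activated C6–H) to the dienone that tautomerises to the phenol.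

Step 8
Reactants: 12 (3S)-2-(2-hydroxy-3-methoxy-4-methylphenyl)-6-methylhepta-1,5-dien-3-yl (2Z)-2-methylbut-2-enoate
Product: 13 (3S)-2-(5-methoxy-4-methyl-3,6-dioxocyclohexa-1,4-dien-1-yl)-6-methylhepta-1,5-dien-3-yl (2Z)-2-methylbut-2-enoate
Conditions: (KSO3)2NO (2.5 equiv), KH2PO4 buffer, acetone/H2O, 0 °C to rt
Reagents that add atoms: potassium nitrosodisulfonate (Fremy's salt), [K+].[K+].[O]N(S(=O)(=O)[O-])S(=O)(=O)[O-]
Why: Teuber oxidation, in which the nitrosodisulfonate radical converts a phenol with a free para position into the para-quinone and delivers the C4 oxygen, alkenes and esters being inert.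

**Compound list**
1 | 6-methylhept-5-en-2-one (sulcatone) | CC(=O)CCC=C(C)C | starting material
2 | (2E)-2-methyl-6-oxohept-2-enal | CC(=O)CC/C=C(\C)C=O | intermediate
3 | (5E,7S)-7-hydroxy-6-methyldeca-5,9-dien-2-one | CC(=O)CC/C=C(\C)[C@H](CC=C)O | intermediate
4 | (5E,7S)-7-hydroxy-6,10-dimethylundeca-5,9-dien-2-one | CC(=O)CC/C=C(\C)[C@H](CC=C(C)C)O | intermediate
5 | 1,2-dimethoxyethene (E/Z mixture) | COC=COC | starting material
6 | (6E,8S)-1,2-dimethoxy-3,7,11-trimethyldodeca-1,6,10-triene-3,8-diol (C3 epimers) | COC=C(OC)C(C)(O)CC/C=C(\C)[C@H](CC=C(C)C)O | intermediate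
7 | (6E,8S)-8-hydroxy-2-methoxy-3,7,11-trimethyldodeca-2,6,10-trienal (2E/2Z mixture) | O=CC(OC)=C(C)CC/C=C(\C)[C@H](CC=C(C)C)O | intermediate
8 | angelic acid, (2Z)-2-methylbut-2-enoic acid | C/C=C(/C)C(=O)O | starting material
9 | (6E,8S)-2-methoxy-3,7,11-trimethyl-1-oxododeca-2,6,10-trien-8-yl (2Z)-2-methylbut-2-enoate (2E/2Z mixture) | O=CC(OC)=C(C)CC/C=C(\C)[C@H](CC=C(C)C)OC(=O)/C(C)=C\C | intermediate
10 | (3S)-2-(2-hydroxy-3-methoxy-4-methylcyclohex-3-en-1-yl)-6-methylhepta-1,5-dien-3-yl (2Z)-2-methylbut-2-enoate (ring diastereomers) | OC1C(OC)=C(C)CCC1C(=C)[C@H](CC=C(C)C)OC(=O)/C(C)=C\C | intermediate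
11 | (3S)-2-(3-methoxy-4-methyl-2-oxocyclohex-3-en-1-yl)-6-methylhepta-1,5-dien-3-yl (2Z)-2-methylbut-2-enoate | O=C1C(OC)=C(C)CCC1C(=C)[C@H](CC=C(C)C)OC(=O)/C(C)=C\C | intermediate
12 | (3S)-2-(2-hydroxy-3-methoxy-4-methylphenyl)-6-methylhepta-1,5-dien-3-yl (2Z)-2-methylbut-2-enoate | Oc1c(OC)c(C)ccc1C(=C)[C@H](CC=C(C)C)OC(=O)/C(C)=C\C | intermediate
13 | (3S)-2-(5-methoxy-4-methyl-3,6-dioxocyclohexa-1,4-dien-1-yl)-6-methylhepta-1,5-dien-3-yl (2Z)-2-methylbut-2-enoate | C=C(C1=CC(=O)C(C)=C(OC)C1=O)[C@H](CC=C(C)C)OC(=O)/C(C)=C\C | target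

**Step count**
Total steps: 8. Longest linear sequence: 8 steps (1 to 13).

**Three steps most likely to fail**

Step 6 (carbonyl-ene closure). The allylic angelate may ionise or act as a neighbouring group at the developing C7 cation, the C8 hydrogen may be transferred in place of a C14 hydrogen, and the 2Z aldehyde may not equilibrate. Fallback: the ester is kept out of the Lewis-acid step and put on last. The fallback sets out from 7, which is silylated (TBSCl, imidazole, DMF) to the silyl ether enal F1. F1 is cyclised with Me2AlCl to the silyl ether cyclohexenol F2. F2 is aromatised with DDQ by way of the silyl ether enone F3 to the silyl ether phenol F4. F4 is oxidised with (KSO3)2NO to the silyl ether quinone F5. F5 is desilylated with HF·pyridine to the hydroxy quinone F6, which is esterified with the pre-formed angelic 2,4,6-trichlorobenzoic anhydride at rt. The fallback comes back to the route at 13.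

Step 7 (DDQ aromatisation). The enone may drift into conjugation with the side-chain alkene before the second hydride is taken, or the electron-rich phenol may be over-oxidised. Fallback: the two dehydrogenations are separated and the second is done through an enol silane instead of by hydride abstraction. The fallback sets out from 10, which is oxidised with MnO2 to the enone 11, now isolated. Soft enolisation (TMSOTf, Et3N, 0 °C) gives the silyl dienol ether F7, and Saegusa–Ito oxidation with Pd(OAc)2 in MeCN gives the dienone that tautomerises. The fallback comes back to the route at 12.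

Step 4 (two-carbon homologation). Lithiation of 1,2-dimethoxyethene and the acid step are argued by analogy with the cyclic dioxene reagent, and enol-ether hydrolysis to an α-hydroxy ketone may compete with the transposition. Fallback: olefination in place of addition and transposition. The fallback sets out from 4. Horner–Wadsworth–Emmons reaction with methyl 2-(dimethoxyphosphoryl)-2-methoxyacetate and NaH (2.2 equiv, THF, reflux) gives the methoxy enoate F8. Reduction with i-Bu2AlH gives the diol F9. TEMPO/PhI(OAc)2 oxidises only the primary allylic alcohol. The fallback comes back to the route at 7.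

**Further compounds**
F1 | step 6 | (6E,8S)-8-[(tert-butyldimethylsilyl)oxy]-2-methoxy-3,7,11-trimethyldodeca-2,6,10-trienal | O=CC(OC)=C(C)CC/C=C(\C)[C@H](CC=C(C)C)O[Si](C)(C)C(C)(C)C
F2 | step 6 | 6-[(3S)-3-[(tert-butyldimethylsilyl)oxy]-6-methylhepta-1,5-dien-2-yl]-2-methoxy-3-methylcyclohex-2-en-1-ol | OC1C(OC)=C(C)CCC1C(=C)[C@H](CC=C(C)C)O[Si](C)(C)C(C)(C)C
F3 | step 6 | 6-[(3S)-3-[(tert-butyldimethylsilyl)oxy]-6-methylhepta-1,5-dien-2-yl]-2-methoxy-3-methylcyclohex-2-en-1-one | O=C1C(OC)=C(C)CCC1C(=C)[C@H](CC=C(C)C)O[Si](C)(C)C(C)(C)C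
F4 | step 6 | 6-[(3S)-3-[(tert-butyldimethylsilyl)oxy]-6-methylhepta-1,5-dien-2-yl]-2-methoxy-3-methylphenol | Oc1c(OC)c(C)ccc1C(=C)[C@H](CC=C(C)C)O[Si](C)(C)C(C)(C)C
F5 | step 6 | 5-[(3S)-3-[(tert-butyldimethylsilyl)oxy]-6-methylhepta-1,5-dien-2-yl]-3-methoxy-2-methylcyclohexa-2,5-diene-1,4-dione | C=C(C1=CC(=O)C(C)=C(OC)C1=O)[C@H](CC=C(C)C)O[Si](C)(C)C(C)(C)C
F6 | step 6 | 5-[(3S)-3-hydroxy-6-methylhepta-1,5-dien-2-yl]-3-methoxy-2-methylcyclohexa-2,5-diene-1,4-dione | C=C(C1=CC(=O)C(C)=C(OC)C1=O)[C@H](CC=C(C)C)O
F7 | step 7 | (3S)-2-[3-methoxy-4-methyl-2-(trimethylsilyloxy)cyclohexa-1,3-dien-1-yl]-6-methylhepta-1,5-dien-3-yl (2Z)-2-methylbut-2-enoate | C[Si](C)(C)OC1=C(CCC(C)=C1OC)C(=C)[C@H](CC=C(C)C)OC(=O)/C(C)=C\C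
F8 | step 4 | methyl (6E,8S)-8-hydroxy-2-methoxy-3,7,11-trimethyldodeca-2,6,10-trienoate (2E/2Z mixture) | COC(=O)C(OC)=C(C)CC/C=C(\C)[C@H](CC=C(C)C)O
F9 | step 4 | (6E,8S)-2-methoxy-3,7,11-trimethyldodeca-2,6,10-triene-1,8-diol (2E/2Z mixture) | OCC(OC)=C(C)CC/C=C(\C)[C@H](CC=C(C)C)O
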